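**Assumption:** the name is taken to mean exactly the given SMILES; atom labels C1–C15 are germacrane numbering (C6 = lactone carbinol, C8 = angelate carbon, C10 = C(CH3)–O, C3 = hemiketal carbon). The route is a design from first principles and has not been run. The sense of the Barbier step (7,8-anti, 8S) is assigned on Zimmerman–Traxler grounds.

## Retrosynthetic overview
1. The hemiketal is the closed form of a 3-keto-10-hydroxy germacranolide; global desilylation of the C10-OTES/C15-OTBS enone closes the THF ring last.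
2. The ten-membered carbocycle is closed at C3–C4 by intramolecular Nozaki–Hiyama–Kishi (NHK) coupling (vinyl iodide + aldehyde), then oxidised to the enone.
3. The C8 angelate is installed by Mitsunobu inversion of the 8-epi alcohol.
4. C7–C8 and the α-methylene-γ-butyrolactone come from a Zn-Barbier coupling of bromobutenolide 8 (C4–C7, C11–C13, C15) with aldehyde 13 (C1–C3, C8–C10, C14).
5. Ring order: butenolide (RCM) → ten-membered ring (NHK) → THF hemiketal. C6 comes from a Sharpless kinetic resolution, C10 from Sharpless epoxidation of geraniol.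

## Route

**Step 1**
Reactants: 1 tert-butyldimethyl(prop-2-yn-1-yloxy)silane; 2 (E)-crotonaldehyde
Product: 3 rac-(E)-1-(tert-butyldimethylsilyloxy)hept-5-en-2-yn-4-ol
Conditions: n-BuLi, THF, −78 °C; then 2, −78 → −40 °C
Reagents that add atoms: none (all atoms from 1 and 2)
Why: 1,2-addition of the lithium acetylide to the enal joins C5–C6 and gives the alkenyl alkynyl carbinol.

**Step 2**
Reactants: 3
Product: 4 (S,E)-1-(tert-butyldimethylsilyloxy)hept-5-en-2-yn-4-ol (recovered alcohol)
Conditions: Ti(OiPr)4, L-(+)-DIPT, TBHP (0.6 equiv), 4 Å MS, CH2Cl2, −20 °C, to ~55–60% conversion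
Reagents that add atoms: none (oxygen goes only into the discarded epoxy alcohol)
Why: Sharpless kinetic resolution; with L-(+)-DIPT the R enantiomer is epoxidised fast (erythro product), leaving (S)-4, which sets C6.

**Step 3**
Reactants: 4
Product: 5 (S,2Z,5E)-1-(tert-butyldimethylsilyloxy)-2-iodohepta-2,5-dien-4-ol
Conditions: Red-Al, THF, 0 °C; then I2, −78 °C
Reagents that add atoms: iodine, II
Why: alkoxide-directed trans-hydroalumination puts H on the carbon next to the carbinol and Al on the distal carbon; iodinolysis with retention gives the Z-vinyl iodide (I cis to C6), and low temperature avoids β-elimination of the silyloxy group.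

**Step 4**
Reactants: 5; 6 2-(bromomethyl)acrylic acid
Product: 7 (S,2Z,5E)-1-(tert-butyldimethylsilyloxy)-2-iodohepta-2,5-dien-4-yl 2-(bromomethyl)acrylate
Conditions: 6, (COCl)2, cat. DMF, CH2Cl2; then 5, iPr2NEt, CH2Cl2, −78 → 0 °C
Reagents that add atoms: 2-(bromomethyl)acryloyl chloride (from 6), C=C(CBr)C(Cl)=O
Why: O-acylation of the secondary alcohol; a hindered base and low temperature avoid SN2′ attack on the allylic bromide, and the stereocentre is untouched.

**Step 5**
Reactants: 7
Product: 8 (S)-3-(bromomethyl)-5-[(Z)-3-(tert-butyldimethylsilyloxy)-2-iodoprop-1-en-1-yl]furan-2(5H)-one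
Conditions: Grubbs II (5–10 mol %), CH2Cl2, 40 °C, 0.01 M
Reagents that add atoms: none
Why: ring-closing metathesis between the propenyl and acrylate olefins gives the trisubstituted butenolide with loss of propene; the iodoalkene is inert to Ru.

**Step 6**
Reactants: 9 geraniol
Product: 10 (2S,3S)-2,3-epoxygeraniol
Conditions: Ti(OiPr)4 (5 mol %), L-(+)-DET (7.5 mol %), TBHP, 4 Å MS, CH2Cl2, −20 °C
Reagents that add atoms: tert-butyl hydroperoxide, CC(C)(C)OO
Why: Sharpless asymmetric epoxidation; L-(+)-tartrate gives the (2S,3S)-epoxide, which sets the C10 C–O stereocentre.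

**Step 7**
Reactants: 10
Product: 11 (S)-3,7-dimethyloct-6-ene-1,3-diol
Conditions: Red-Al, THF, 0 °C → rt
Reagents that add atoms: none
Why: intramolecular hydride delivery from the alkoxyaluminate opens the 2,3-epoxy alcohol at C2 to give the 1,3-diol; the tertiary C–O bond is untouched, so configuration is retained.

**Step 8**
Reactants: 11
Product: 12 (S)-3,7-dimethyl-1,3-bis(triethylsilyloxy)oct-6-ene
Conditions: TESOTf, 2,6-lutidine, CH2Cl2, −78 → 0 °C
Reagents that add atoms: triethylsilyl triflate, CC[Si](CC)(CC)OS(=O)(=O)C(F)(F)F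
Why: exhaustive silylation; the triflate is reactive enough for the tertiary alcohol.

**Step 9**
Reactants: 12
Product: 13 (S)-3,7-dimethyl-3-(triethylsilyloxy)oct-6-enal
Conditions: (COCl)2, DMSO, CH2Cl2, −78 → −30 °C; then Et3N
Reagents that add atoms: none
Why: Swern conditions selectively cleave and oxidise the primary TES ether to the aldehyde, leaving the tertiary TES ether intact.

**Step 10**
Reactants: 8; 13
Product: 14 (4R,5S)-4-[(1S,3S)-1-hydroxy-3,7-dimethyl-3-(triethylsilyloxy)oct-6-en-1-yl]-5-[(Z)-3-(tert-butyldimethylsilyloxy)-2-iodoprop-1-en-1-yl]-3-methylidenedihydrofuran-2(3H)-one (trans lactone, 8S = 8-epi carbinol)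
Conditions: Zn dust, THF/sat. aq NH4Cl, 0 °C → rt
Reagents that add atoms: none (all atoms from 8 and 13)
Why: Barbier allylation (SE2′) through a chair transition state forms C7–C8 anti to the C6 substituent (trans lactone, sets C7) and gives the 7,8-anti carbinol (8S); the exocyclic methylene is unveiled and the vinyl iodide is inert to Zn.

**Step 11**
Reactants: 14; 15 angelic acid
Product: 16 the (8R)-angelate: (1R,3S)-1-[(3R,2S)-2-[(Z)-3-(tert-butyldimethylsilyloxy)-2-iodoprop-1-en-1-yl]-4-methylidene-5-oxotetrahydrofuran-3-yl]-3,7-dimethyl-3-(triethylsilyloxy)oct-6-en-1-yl (Z)-2-methylbut-2-enoate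
Conditions: PPh3, DIAD, 15, toluene, 0 °C → rt
Reagents that add atoms: angelic acid, C/C=C(/C)C(=O)O
Why: Mitsunobu esterification inverts C8 (8S → 8R) while installing the ester; the acid acts only as a carboxylate nucleophile, so there is no angelate → tiglate isomerisation.

**Step 12**
Reactants: 16
Product: 17 the C3 aldehyde (CH=CMe2 terminus of 16 cleaved to CHO)
Conditions: O3, CH2Cl2/MeOH, pyridine, Sudan III end-point, −78 °C; then PPh3
Reagents that add atoms: ozone, [O-][O+]=O
Why: chemoselective ozonolysis; the electron-rich trialkyl olefin reacts far faster than the angelate, the α-methylene lactone and the iodoalkene.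

**Step 13**
Reactants: 17
Product: 18 (4Z,6R,7R,8R,10S)-8-angeloyloxy-15-(tert-butyldimethylsilyloxy)-3-hydroxy-10-(triethylsilyloxy)germacra-4,11(13)-dien-6,12-olide (C3 epimers)
Conditions: CrCl2 (8 equiv), NiCl2 (cat.), DMSO/THF, rt, 3 mM, slow addition
Reagents that add atoms: none
Why: intramolecular Nozaki–Hiyama–Kishi coupling forms C3–C4 and the ten-membered ring with retention of the Z olefin; it tolerates the lactone, ester and silyl ethers, and the new C3 carbinol configuration is irrelevant.

**Step 14**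
Reactants: 18
Product: 19 the corresponding 3-oxo (Z)-enone
Conditions: Dess–Martin periodinane, NaHCO3, CH2Cl2, rt
Reagents that add atoms: none
Why: mild oxidation of the allylic alcohol to the enone, converging both C3 epimers.

**Step 15**
Reactants: 19
Product: 20 niveusin B
Conditions: HF·pyridine, pyridine/THF, 0 °C → rt
Reagents that add atoms: none
Why: global desilylation; the freed C10-OH adds to the C3 ketone (transannular hemiketalisation), and the bridged geometry allows only the 3R hemiketal.

## Compound list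
1 | tert-butyldimethyl(prop-2-yn-1-yloxy)silane | C#CCO[Si](C)(C)C(C)(C)C | starting material
2 | (E)-crotonaldehyde | C/C=C/C=O | starting material
3 | rac-(E)-1-(TBSO)hept-5-en-2-yn-4-ol | CC(C)(C)[Si](C)(C)OCC#CC(O)/C=C/C | intermediate
4 | (S,E)-1-(TBSO)hept-5-en-2-yn-4-ol | CC(C)(C)[Si](C)(C)OCC#C[C@@H](O)/C=C/C | intermediate
5 | (S,2Z,5E)-1-(TBSO)-2-iodohepta-2,5-dien-4-ol | CC(C)(C)[Si](C)(C)OC/C(I)=C/[C@@H](O)/C=C/C | intermediate
6 | 2-(bromomethyl)acrylic acid | C=C(CBr)C(=O)O | starting material
7 | (S,2Z,5E)-1-(TBSO)-2-iodohepta-2,5-dien-4-yl 2-(bromomethyl)acrylate | CC(C)(C)[Si](C)(C)OC/C(I)=C/[C@@H](OC(=O)C(=C)CBr)/C=C/C | intermediate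
8 | (S)-3-(bromomethyl)-5-[(Z)-3-(TBSO)-2-iodoprop-1-enyl]furan-2(5H)-one | CC(C)(C)[Si](C)(C)OC/C(I)=C/[C@H]1OC(=O)C(CBr)=C1 | intermediate
9 | geraniol | CC(C)=CCC/C(C)=C/CO | starting material
10 | (2S,3S)-2,3-epoxygeraniol | CC(C)=CCC[C@@]1(C)[C@H](CO)O1 | intermediate
11 | (S)-3,7-dimethyloct-6-ene-1,3-diol | CC(C)=CCC[C@@](C)(CCO)O | intermediate
12 | (S)-3,7-dimethyl-1,3-bis(triethylsilyloxy)oct-6-ene | CC(C)=CCC[C@@](C)(CCO[Si](CC)(CC)CC)O[Si](CC)(CC)CC | intermediate
13 | (S)-3,7-dimethyl-3-(triethylsilyloxy)oct-6-enal | CC(C)=CCC[C@@](C)(CC=O)O[Si](CC)(CC)CC | intermediate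
14 | Barbier adduct, trans lactone, 8S alcohol | CC(C)(C)[Si](C)(C)OC/C(I)=C/[C@H]1OC(=O)C(=C)[C@@H]1[C@@H](O)C[C@](C)(CCC=C(C)C)O[Si](CC)(CC)CC | intermediate
15 | angelic acid, (Z)-2-methylbut-2-enoic acid | C/C=C(/C)C(=O)O | starting material
16 | 8R angelate | CC(C)(C)[Si](C)(C)OC/C(I)=C/[C@H]1OC(=O)C(=C)[C@@H]1[C@H](OC(=O)/C(C)=C\C)C[C@](C)(CCC=C(C)C)O[Si](CC)(CC)CC | intermediate
17 | C3 aldehyde | CC(C)(C)[Si](C)(C)OC/C(I)=C/[C@H]1OC(=O)C(=C)[C@@H]1[C@H](OC(=O)/C(C)=C\C)C[C@](C)(CCC=O)O[Si](CC)(CC)CC | intermediate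
18 | macrocyclic C3 allylic alcohol (epimers) | C=C1C(=O)O[C@@H]2/C=C(/CO[Si](C)(C)C(C)(C)C)C(O)CC[C@](C)(O[Si](CC)(CC)CC)C[C@@H](OC(=O)/C(C)=C\C)[C@@H]12 | intermediate
19 | macrocyclic 3-oxo enone | C=C1C(=O)O[C@@H]2/C=C(/CO[Si](C)(C)C(C)(C)C)C(=O)CC[C@](C)(O[Si](CC)(CC)CC)C[C@@H](OC(=O)/C(C)=C\C)[C@@H]12 | intermediate
20 | niveusin B | C=C1C(=O)O[C@@H]2/C=C(/CO)[C@@]3(O)CC[C@@](C)(C[C@@H](OC(=O)/C(C)=C\C)[C@@H]12)O3 | target

## Summary
Total steps: 15.
Longest linear sequence: 11 steps (steps 1–5, then 10–15); the geraniol branch is 4 steps (6–9).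

Three steps most likely to fail, each with a fallback:
1. **Step 11, Mitsunobu inversion at hindered C8** (risk: elimination or no reaction). Fallback: redox inversion instead of SN2 — oxidise 14 to the C8 ketone (DMP), reduce under reagent control (CBS) to the 8R alcohol, then acylate with retention using the angelic acid/2,4,6-trichlorobenzoyl mixed anhydride without DMAP.
2. **Step 13, NHK closure of the strained ten-membered ring** (risk: oligomers or reduction). Fallback: change the ring-closing bond — form C3–C4 first by intermolecular NHK of a protected form of iodide 5 with the C3 aldehyde, build the bromobutenolide afterwards, and close the ring at C7–C8 by intramolecular Zn or CrCl2 Barbier allylation.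
3. **Step 5, RCM of the 2-(bromomethyl)acrylate** (risk: allylic bromide and hindered acrylate stall the catalyst). Fallback: acylate 5 with acryloyl chloride, run the RCM to the unsubstituted butenolide, then add C13 by Morita–Baylis–Hillman hydroxymethylation (aq. CH2O, imidazole) and convert to the bromide (PBr3).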